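The target was what I wanted from these flasks, and in the dusk run it rose like the step response of a first-order lag. So I wrote it as S times the spent fraction of substrate. S is the share of spent substrate that ends as target (its selectivity), the spent fraction is one minus e^(−n), and n = t/τ counts the time constants τ that fit into the time t allowed.

| flask | substrate | first nucleophile | gas | temperature | remark | time |
|---|---|---|---|---|---|---|
| autumn | 0.032 M | 3 equiv | 27 mM (held) | 20 °C | run made earlier |  |
| dusk | 0.11 M | 3 equiv | 27 mM (held) | 42 °C | run made earlier |  |
| dawn | 0.050 M | 3.5 equiv | 27 mM (held) | 20 °C | run made earlier |  |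
| beta | 0.030 M | 6.00 equiv | 27 mM (held) | 50 °C |  | 50 min |
| alpha | 0.10 M | 3.00 equiv | 27 mM (held) | 50 °C |  | 50 min |
| theta | 0.050 M | 3.00 equiv | 27 mM (held) | 50 °C |  | 50 min |
| epsilon | 0.050 M | 3.00 equiv | 27 mM (held) | 35 °C |  | 50 min |
| zeta | 0.025 M | 2.00 equiv | 27 mM (held) | 10 °C |  | 50 min |
| eta | 0.080 M | 6.00 equiv | 27 mM (held) | 20 °C |  | 50 min |

| autumn: time / min | autumn: target / % | dusk: time / min | dusk: target / % | dawn: time / min | dawn: target / % |
|---|---|---|---|---|---|
| 40.0 | 13.8 | 4.00 | 21.1 | 20.0 | 8.2 |
| 80.0 | 20.9 | 12.0 | 49.1 | 50.0 | 17.0 |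
| 120 | 25.7 | 25.0 | 61.3 | 120 | 30.5 |
| 180 | 34.3 | 40.0 | 66.6 | 180 | 39.3 |

(standard deviation of a reading: 1 percentage point)

1. ranking by amount of target, in percent of the substrate charged, from high to low, at 50 min (beta / alpha / theta / epsilon / zeta / eta)
2. the amount of target, in percent of the substrate charged of the flask you put first, at 50 min
3. the amount of target, in percent of the substrate charged of the flask you put last, at 50 min

- the numbers in the tables scatter by 1 percentage point (one standard deviation)
- at the start none of the gas is in solution

I first asked which inputs had to be known well. Where n is large, τ drops out and target follows S; where n is small, target goes as S·t/τ, so an error in τ passes straight through. Temperature looked the strong setting: the first slope of target in dusk at 42 °C stood 12.9 times that in dawn at 20 °C, with the substrate and first nucleophile charges differing too. The first nucleophile looked weaker: from 0.0960 M in autumn to 0.175 M in dawn, with substrate changing too, the last reading rose from 34.3 % to 39.3 %. The gas stood at 27 mM in every run, so I could not weigh it.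

Then came the number. Taking its last reading as the plateau, dusk gave τ = 8.98 min. Taking S alike in dusk and dawn, the slope ratio gave 116 min, the time constant of substrate at 20 °C. The same ratio, read as a constant factor per degree, gave 369 min at 10 °C. In 50 min, n came to 14.1 at 50 °C, 2.47 for epsilon, 0.433 for eta and 0.136 for zeta. I therefore ranked by n, and ranked the 50 °C flasks by first-nucleophile molarity: alpha 0.300 M, beta 0.180 M, theta 0.150 M. I put alpha at dusk's last reading, 66.6 %. For zeta, autumn's S of 43.4 % gave 5.51 %.

The forecast, made on the ground that “Heat therefore favours both speed and selectivity”, ran alpha > beta > theta > epsilon > eta > zeta, my order too, with 76 % first and 4.5 % last.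

The flasks gave alpha > beta > theta > epsilon > eta > zeta, with 71.0 % against my 66.6 % and 3.71 % against my 5.51 %. Eta still held 64 % of its substrate at 50.0 min, and 116 min gives e^(−n) = 65.0 % for it.

    substrate → intermediate (k = 0.190 min⁻¹, Ea = 92.0 kJ mol⁻¹)
    first nucleophile + intermediate → target (k = 37.0 M⁻¹ min⁻¹, Ea = 38.0 kJ mol⁻¹)
    second nucleophile + intermediate → other capture product (k = 250 M⁻¹ min⁻¹, Ea = 58.0 kJ mol⁻¹)
    intermediate → solvolysis product (k = 2.00 min⁻¹, Ea = 76.0 kJ mol⁻¹)
    gas ⇌ second nucleophile, rate k5*(csat - [second nucleophile]) (kL = 0.0410 min⁻¹)
    2 substrate → self-condensation product (k = 0.180 M⁻¹ min⁻¹, Ea = 51.0 kJ mol⁻¹)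
    (constants at 50 °C)

Zeta left until 3.0 h is the second flask. I scaled 116 min to 369 min for it, as before, which made n = 0.488, so I reckoned that e^(−n) = 61.4 % of the substrate remained; the computed flask held 69 %.

The numbers in the tables stem from a simulated flask from invented constants; the scatter is artificial.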